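## Retrosynthetic overview

1. Target 14 ⇒ dimethyl ether 13 (aryl ether cleavage). 13 is cut at the chain bond C7'–C8' into spiro enol ether 8 and 1-bromotetracosane 10, which are joined by an oxidative ring-opening/nickel radical cross-coupling.
2. Enabling feature: C2 of the γ-pyrone ring plus chain carbons C1'–C7' are the eight carbons of cyclooctanone. At the 4-methoxy-2H-chromene level the ring O1–C2–C3–C4–C4a–C8a is one electron and one C2–C bond away from an aromatic chromenylium ion, so oxidation should expel C7' as a primary radical.
3. 8 ⇒ spirochromanone 6 (enolate O-methylation) ⇒ acetophenone 3 + cyclooctanone 4 (Kabbe condensation). 3 ⇒ 2,4,6-trimethoxytoluene 1, where acylation and ortho-demethylation place the free OH next to the C-methyl group, which becomes the 8-methyl.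
4. Ring order: the benzene ring is bought. The dihydropyranone and the temporary spiro-cyclooctane are set up in step 2. The cyclooctane is opened and the pyranone aromatised in step 5.

Key step: step 5

Remark: the side chain is read as n-hentriacontyl and numbered C1' (on C2 of the chromone) to C31'. The target has no stereocentre, so no stereocontrol is needed.

## Route

Step 1
Reactants: 1 2,4,6-trimethoxytoluene
Product: 3 1-(2-hydroxy-4,6-dimethoxy-3-methylphenyl)ethanone, via trimethoxy-methylacetophenone 2 (not isolated)
Conditions: AcCl (1.2 equiv), AlCl3 (2.5 equiv), CH2Cl2, 0 °C → rt; aq. HCl work-up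
Reagents that add atoms: acetyl chloride, CC(=O)Cl
Why: Friedel–Crafts acylation at one of the two equivalent, strongly activated ring positions gives 2, and excess AlCl3 then cleaves one ortho-methoxy group through the aluminium chelate with the new ketone, preferentially the ether buttressed between acetyl and C-methyl (twisted out of the ring plane), which leaves the free OH next to the methyl group.

Step 2
Reactants: 3 1-(2-hydroxy-4,6-dimethoxy-3-methylphenyl)ethanone; 4 cyclooctanone
Product: 6 5,7-dimethoxy-8-methylspiro[chromane-2,1'-cyclooctan]-4-one, via cyclooctylidene enone 5 (not isolated)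
Conditions: 4 (2 equiv), pyrrolidine (0.5 equiv, catalyst), toluene, Dean–Stark, reflux
Reagents that add atoms: none
Why: In the Kabbe condensation, iminium/enamine activation by pyrrolidine condenses the acetyl CH3 with cyclooctanone to enone 5, and the only free phenol closes the ring by 6-endo-trig oxa-Michael addition, so O1 ends up next to C8–CH3.

Step 3
Reactants: 6 5,7-dimethoxy-8-methylspiro[chromane-2,1'-cyclooctan]-4-one
Product: 8 4,5,7-trimethoxy-8-methylspiro[chromene-2,1'-cyclooctane], via potassium enolate 7 (not isolated)
Conditions: KHMDS (1.15 equiv), 18-crown-6 (1.2 equiv), THF, −78 °C; MeOTf (1.3 equiv), −78 → −20 °C; Et3N quench, basic alumina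
Reagents that add atoms: methyl triflate, COS(=O)(=O)C(F)(F)F
Why: This is enolate O-alkylation, in which a crown-separated potassium enolate and a hard methylating agent favour attack at oxygen, C3 is shielded by the neighbouring quaternary spiro carbon, and the in-ring C2–O1 bond overlaps poorly with the enolate π system, so phenoxide expulsion should stay slow at −78 °C.

Step 4
Reactants: 9 tetracosan-1-ol
Product: 10 1-bromotetracosane
Conditions: CBr4 (1.2 equiv), PPh3 (1.25 equiv), CH2Cl2/THF, 0 → 35 °C
Reagents that add atoms: carbon tetrabromide, BrC(Br)(Br)Br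
Why: In the Appel reaction the alkoxyphosphonium ion of the primary alcohol is displaced by bromide in a clean SN2 step.

Step 5
Reactants: 8 4,5,7-trimethoxy-8-methylspiro[chromene-2,1'-cyclooctane] (1.5 equiv); 10 1-bromotetracosane
Product: 13 2-hentriacontyl-5,7-dimethoxy-8-methyl-4H-chromen-4-one, via chromenylium heptyl radical 11 (not isolated), via hentriacontylchromenylium bromide 12 (not isolated)
Conditions: 4CzIPN (2 mol %), NiBr2·glyme (10 mol %), 4,4'-dimethoxy-2,2'-bipyridine (12 mol %), 3 Å MS, DMA/PhCF3 1:1, Ar, blue LEDs (450 nm), 40 °C; then dark, 60 °C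
Reagents that add atoms: none
Why: Proposed new method: excited 4CzIPN oxidises the electron-rich aryl enol ether 8 to its radical cation (spin mainly on C3, charge on C4–OMe, O1 and the arene); since the allylic carbon C2 is quaternary no proton can be lost there, and the pseudo-axial C2–CH2 bond of the cyclooctane, which overlaps with the π system, should break to give the aromatic 4-methoxychromenylium ion carrying the primary C7' radical (11). A thermochemical cycle (weak, doubly activated C2–C bond, easy oxidation of 8, hard reduction of the trialkoxychromenylium ion) puts this cleavage near thermoneutral, helped by the roughly 10 kcal/mol strain of cyclooctane and the entropy of ring opening, and capture of 11 by low-valent nickel makes it irreversible. Nickel then activates bromide 10 by halogen abstraction and rebound, reductive elimination from Ni(III) forms the C7'–C8' bond (12), the reduced photocatalyst returns Ni(I) to Ni(0), and the bromide ion set free removes the 4-O-methyl group of 12 by SN2 attack, so the step is redox-neutral, base-free and ends at the neutral chromone 13. The closest known reaction type is the aromatisation-driven ring-opening cross-coupling of ketone-derived spiro-dihydroquinazolinones (and of 4-alkyl-1,4-dihydropyridines) with alkyl bromides under nickel/photoredox dual catalysis; new here are the oxygen heterocycle and the carbon-centred enol ether radical cation as the trigger. No ring is closed and no stereocentre is made: the cyclooctane is opened, and its two C2–CH2 bonds are constitutionally equivalent, so either cleavage gives the same chain. The selectivities needed are C–C cleavage over loss of the enol O-methyl group or of a proton from the 8-methyl group, secured by the robust methyl (not silyl) enol ether and the absence of base, and cross- over homo-coupling, secured because one partner arises only by oxidation at the photocatalyst and the other only by reduction at nickel.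

Step 6
Reactants: 13 2-hentriacontyl-5,7-dimethoxy-8-methyl-4H-chromen-4-one
Product: 14 2-hentriacontyl-5,7-dihydroxy-8-methyl-4H-chromen-4-one
Conditions: BBr3 (6 equiv), CH2Cl2, 0 °C → rt; ice-water quench
Reagents that add atoms: none
Why: BBr3 aryl methyl ether cleavage removes the 5-OMe group with assistance from the peri carbonyl and the 7-OMe group with excess reagent, and the anhydrous Lewis-acid conditions at or below room temperature keep the pyrone ring closed, so no Wessely–Moser opening and re-closure can move the methyl group from C8 to C6.

## Compound list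

1 | 2,4,6-trimethoxytoluene | Cc1c(OC)cc(OC)cc1OC | starting material
2 | 1-(2,4,6-trimethoxy-3-methylphenyl)ethanone | CC(=O)c1c(OC)c(C)c(OC)cc1OC | intermediate
3 | 1-(2-hydroxy-4,6-dimethoxy-3-methylphenyl)ethanone | CC(=O)c1c(O)c(C)c(OC)cc1OC | intermediate
4 | cyclooctanone | O=C1CCCCCCC1 | starting material
5 | 2-cyclooctylidene-1-(2-hydroxy-4,6-dimethoxy-3-methylphenyl)ethanone | COc1cc(OC)c(C(=O)C=C2CCCCCCC2)c(O)c1C | intermediate
6 | 5,7-dimethoxy-8-methylspiro[chromane-2,1'-cyclooctan]-4-one | O=C1CC2(CCCCCCC2)Oc2c(C)c(OC)cc(OC)c12 | intermediate
7 | potassium 5,7-dimethoxy-8-methylspiro[chromene-2,1'-cyclooctan]-4-olate | [K+].[O-]C1=CC2(CCCCCCC2)Oc2c(C)c(OC)cc(OC)c12 | intermediate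
8 | 4,5,7-trimethoxy-8-methylspiro[chromene-2,1'-cyclooctane] | COC1=CC2(CCCCCCC2)Oc2c(C)c(OC)cc(OC)c12 | intermediate
9 | tetracosan-1-ol | CCCCCCCCCCCCCCCCCCCCCCCCO | starting material
10 | 1-bromotetracosane | CCCCCCCCCCCCCCCCCCCCCCCCBr | intermediate
11 | 7-(4,5,7-trimethoxy-8-methylchromenylium-2-yl)heptyl radical | [CH2]CCCCCCc1cc(OC)c2c(OC)cc(OC)c(C)c2[o+]1 | intermediate
12 | 2-hentriacontyl-4,5,7-trimethoxy-8-methylchromenylium bromide | CCCCCCCCCCCCCCCCCCCCCCCCCCCCCCCc1cc(OC)c2c(OC)cc(OC)c(C)c2[o+]1.[Br-] | intermediate
13 | 2-hentriacontyl-5,7-dimethoxy-8-methyl-4H-chromen-4-one | CCCCCCCCCCCCCCCCCCCCCCCCCCCCCCCc1cc(=O)c2c(OC)cc(OC)c(C)c2o1 | intermediate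
14 | 2-hentriacontyl-5,7-dihydroxy-8-methyl-4H-chromen-4-one | CCCCCCCCCCCCCCCCCCCCCCCCCCCCCCCc1cc(=O)c2c(O)cc(O)c(C)c2o1 | target

## Step count and risks

Total step count: 6. Longest linear sequence: 5 (steps 1, 2, 3, 5, 6).

**Step 5 (Proposed new method).**
- Risk at the radical cation: it may take the electron back, or lose its O-methyl group or a proton of the 8-methyl group, faster than the C2–CH2 bond breaks.
- Risk at the chromenylium ion: it may build up before it is demethylated and intercept the reduced photocatalyst, which would starve the nickel cycle.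
- Risk at the bromide: it may be used up by homocoupling or hydrodehalogenation.
- Fallback (known chemistry, same bond): it sets out from 3 and comes back at 13.
  - Claisen condensation of 3 with commercial methyl oct-7-enoate (C=CCCCCCC(=O)OC; NaH, THF, reflux) should give 1-(2-hydroxy-4,6-dimethoxy-3-methylphenyl)dec-9-ene-1,3-dione F1.
  - Acid-catalysed cyclodehydration (cat. TsOH, toluene, 80 °C) should give 2-(hept-6-en-1-yl)-5,7-dimethoxy-8-methyl-4H-chromen-4-one F2.
  - Hydroboration of the terminal alkene with 9-BBN (1.1 equiv, THF, 0 °C → rt) should be faster than attack on the vinylogous ester carbonyl and give 2-[7-(9-borabicyclo[3.3.1]nonan-9-yl)heptyl]-5,7-dimethoxy-8-methyl-4H-chromen-4-one F3.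
  - F3 is coupled without isolation with bromide 10 in an alkyl–alkyl Suzuki–Miyaura reaction (Pd(OAc)2, PCy3, K3PO4·H2O, THF, rt) to give 13.

**Step 3.**
- Risk: methylation at C3 instead of oxygen, opening of the enolate by expulsion of the phenoxide followed by methylation of that phenoxide, or hydrolysis of the enol ether during purification.
- Fallback: it sets out from 6, comes back at 8, and avoids any enolate.
  - Acid-catalysed ketalisation (HC(OMe)3, cat. TsOH, MeOH) should give 4,4,5,7-tetramethoxy-8-methylspiro[chromane-2,1'-cyclooctane] F4.
  - Heating F4 in toluene with catalytic pyridinium p-toluenesulfonate while methanol is distilled off should eliminate one methoxy group to give 8.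

**Step 2.**
- Risk: slow condensation, because cyclooctanone resists the sp2 → sp3 change (transannular strain) and the acetophenone is electron-rich and hindered. Self-condensation of cyclooctanone or incomplete oxa-Michael closure may also occur.
- Fallback: it sets out from 3 and 4, comes back at 6, and replaces the amine-catalysed condensation by a directed aldol.
  - Double deprotonation of 3 (LDA, 2.2 equiv, THF, −78 °C), optional transmetalation with CeCl3, and addition to 4 should give 1-(2-hydroxy-4,6-dimethoxy-3-methylphenyl)-2-(1-hydroxycyclooctyl)ethanone F5.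
  - Acid (cat. TsOH, toluene, reflux) should dehydrate F5 and close the ring to 6.

## Further compounds

F1 | step 5 | 1-(2-hydroxy-4,6-dimethoxy-3-methylphenyl)dec-9-ene-1,3-dione | C=CCCCCCC(=O)CC(=O)c1c(O)c(C)c(OC)cc1OC
F2 | step 5 | 2-(hept-6-en-1-yl)-5,7-dimethoxy-8-methyl-4H-chromen-4-one | C=CCCCCCc1cc(=O)c2c(OC)cc(OC)c(C)c2o1
F3 | step 5 | 2-[7-(9-borabicyclo[3.3.1]nonan-9-yl)heptyl]-5,7-dimethoxy-8-methyl-4H-chromen-4-one | COc1cc(OC)c2c(=O)cc(CCCCCCCB3C4CCCC3CCC4)oc2c1C
F4 | step 3 | 4,4,5,7-tetramethoxy-8-methylspiro[chromane-2,1'-cyclooctane] | COC1(OC)CC2(CCCCCCC2)Oc2c(C)c(OC)cc(OC)c12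
F5 | step 2 | 1-(2-hydroxy-4,6-dimethoxy-3-methylphenyl)-2-(1-hydroxycyclooctyl)ethanone | COc1cc(OC)c(C(=O)CC2(O)CCCCCCC2)c(O)c1C
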